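**Retrosynthetic overview**
- 26 ⇒ 2-bromoenone 9 + cis-boryl(stannyl)alkene 24 (C–Cl by chlorodeboronation; ring C2–alkenyl bond by Stille coupling); 24 ⇒ acid 19 + amine 22 (amide bond), 22 coming from N-propargylphthalimide 20 by syn borylstannylation, which fixes the (E) chloroalkene.
- Feature used: the 2,3-disubstituted cyclohex-2-enone ring (C1 carbonyl, C2, C3 methyl, C6 methyl stereocentre next to C1, where it is epimerisable) is an isomer of acyclic bromoalkynyl methyl ketone 6, in which that carbon is a robust propargylic methine; 9 ⇒ 6 by gold-catalysed, methanol-relayed endo alkyne–carbonyl metathesis (the only ring, closed in step 4).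
- 6 ⇒ propanal 1 + methyl vinyl ketone 2: organocatalytic Michael addition (sets the ring methyl centre), dibromo-olefination, loss of HBr.
- 19 ⇒ methyl 3-oxooctanoate 10: asymmetric hydrogenation (sets C7), O-methylation, reduction, vinyl addition, Johnson–Claisen rearrangement (sets the 4E alkene), saponification.

Key step: step 4

Remark: in steps 2–4 the chain is numbered as hept-6-yn-2-one (C2 ketone, C5 methine, C6/C7 alkyne carbons); the ring is numbered as cyclohex-2-en-1-one.

**Route**

Step 1
Reactants: 1 propanal; 2 but-3-en-2-one (methyl vinyl ketone)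
Product: 3 (S)-2-methyl-5-oxohexanal
Conditions: (R)-2-(methoxydiphenylmethyl)pyrrolidine (5 mol%), ethyl 3,4-dihydroxybenzoate (20 mol%), neat, 4 °C
Reagents that add atoms: none
Why: Enamine-catalysed Michael addition of an aldehyde to an enone: the E-enamine of propanal adds to the hydrogen-bond-activated enone through the face remote from the CPh2OMe group, which with the (R)-catalyst sets the (S) methyl centre, the same facial sense as in diarylprolinol ether additions of aldehydes to nitroalkenes.

Step 2
Reactants: 3 (S)-2-methyl-5-oxohexanal; 4 carbon tetrabromide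
Product: 5 (S)-7,7-dibromo-5-methylhept-6-en-2-one
Conditions: CBr4, PPh3, Zn, CH2Cl2, rt (ylide formation); then 3, 0 °C
Reagents that add atoms: none
Why: Ramirez dibromo-olefination (first half of the Corey–Fuchs sequence): the ylide made with zinc is free of base and of Ph3PBr2, attacks the aldehyde much faster than the methyl ketone and leaves the α-methyl centre untouched.

Step 3
Reactants: 5 (S)-7,7-dibromo-5-methylhept-6-en-2-one
Product: 6 (S)-7-bromo-5-methylhept-6-yn-2-one
Conditions: Bu4NF·3H2O (5 equiv), DMF, 60 °C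
Reagents that add atoms: none
Why: E2 dehydrobromination of a 1,1-dibromoalkene to the 1-bromoalkyne: hydrated fluoride removes the vinylic hydrogen anti to bromine and stops at the bromoalkyne, and it is too weak a base to enolise the ketone appreciably or to touch the allylic methine.

Step 4
Reactants: 6 (S)-7-bromo-5-methylhept-6-yn-2-one
Product: 9 (S)-2-bromo-3,6-dimethylcyclohex-2-en-1-one, via bromomethylidene ketal 7 (not isolated), via methoxy ketone 8 (not isolated)
Conditions: (Ph3P)AuNTf2 (5 mol%), MeOH (0.3 equiv), ClCH2CH2Cl, rt to 50 °C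
Reagents that add atoms: none
Why: Proposed new method: the cationic monovalent gold complex binds the bromoalkyne and the ketone oxygen adds 6-exo-dig to C6, the carbon remote from bromine and the one that gold-catalysed hydration of bromoalkynes oxygenates, to give a cyclic oxocarbenium ion carrying an exocyclic C7 bromo(aurio)alkene. That alkene carbon is held anti to the oxocarbenium carbon C2, and an oxete joining them would be a bridgehead alkene of an oxabicyclo[3.1.1]heptene, so a direct [2+2]/retro-[2+2] is not available and methanol is used as a catalytic relay: it caps the oxocarbenium ion and protodeauration gives bromomethylidene ketal 7. The Lewis-acidic gold cation or trace HNTf2 reopens 7 at the ring O–C2 bond to a methoxycarbenium ion tethered to the C6=C7 bromo-enol, whose 6-(enolendo)-exo-trig aldol closure (a Ferrier-type carbocyclisation) forms the C7–C2 bond of the carbocycle as methoxy ketone 8, and loss of methanol from 8 gives the conjugated enone and returns the relay. The net change is an endo-mode alkyne–carbonyl metathesis (both alkyne carbons in the ring, the ketone oxygen moved to C6, the later ring C1); the closest known reactions are gold- or acid-catalysed exo-mode alkyne–ketone metathesis, gold-catalysed hydrative cyclisation of 1,6-diynes to 3-methylcyclohexenones, gold-catalysed alkoxycyclisation of alkynyl ketones and the Ferrier carbocyclisation of 6-alkylidene tetrahydropyranyl acetals. No stereocentre is created (those of 7 and 8 are lost again), and the C5 methyl centre stays a propargylic or allylic carbon until the ring is closed and meets no base. The step needs oxygen delivery to C6 and not to C7 (which would end in an acylcyclopentene), secured by the polarisation of the alkyne by bromine together with the six-membered mode of attack, and it needs C7 to act as the nucleophile towards C2, secured because the enol is generated only at C6=C7 beside the activated C2.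

Step 5
Reactants: 10 methyl 3-oxooctanoate
Product: 11 methyl (S)-3-hydroxyoctanoate
Conditions: H2 (50 atm), RuCl2[(S)-BINAP] (0.1 mol%), MeOH, 50 °C
Reagents that add atoms: none
Why: Noyori asymmetric hydrogenation of a β-keto ester: the chelated substrate is reduced on the face fixed by (S)-BINAP, the mirror image of the (R)-BINAP/(R)-3-hydroxybutanoate case, which sets the (S) carbinol centre.

Step 6
Reactants: 11 methyl (S)-3-hydroxyoctanoate
Product: 12 methyl (S)-3-methoxyoctanoate
Conditions: Me3OBF4, 1,8-bis(dimethylamino)naphthalene, CH2Cl2, rt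
Reagents that add atoms: trimethyloxonium tetrafluoroborate, C[O+](C)C.F[B-](F)(F)F
Why: O-Methylation with Meerwein's salt buffered by a non-nucleophilic base: no alkoxide is formed, so retro-aldol cleavage and β-elimination are avoided and the stereocentre is not touched.

Step 7
Reactants: 12 methyl (S)-3-methoxyoctanoate
Product: 13 (S)-3-methoxyoctanal
Conditions: i-Bu2AlH (1.05 equiv), CH2Cl2, −78 °C; then MeOH, aq. KNaC4H4O6 (Rochelle salt)
Reagents that add atoms: none
Why: Partial reduction of an ester with i-Bu2AlH: the hydride adduct, held on aluminium by chelation to the β-methoxy group, survives at −78 °C and gives the aldehyde only on work-up, and the aldehyde is used at once to avoid loss of methanol.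

Step 8
Reactants: 13 (S)-3-methoxyoctanal; 14 vinylmagnesium bromide
Product: 15 (5S)-5-methoxydec-1-en-3-ol (both C3 epimers)
Conditions: THF, −78 to 0 °C; aq. NH4Cl
Reagents that add atoms: none
Why: Grignard 1,2-addition to the aldehyde: the new C3 carbinol forms as both epimers, which does not matter because C3 becomes an alkene carbon in step 9.

Step 9
Reactants: 15 (5S)-5-methoxydec-1-en-3-ol; 16 triethyl orthoacetate
Product: 18 ethyl (4E,7S)-7-methoxydodec-4-enoate, via ketene acetal 17 (not isolated)
Conditions: MeC(OEt)3 (excess), EtCO2H (cat.), 140 °C, EtOH distilled off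
Reagents that add atoms: none
Why: Johnson–Claisen rearrangement: acid-catalysed exchange gives the mixed ketene acetal, whose [3,3] shift through a chair with the carbinol substituent equatorial gives the (E) alkene from either epimer and leaves the methoxy centre untouched.

Step 10
Reactants: 18 ethyl (4E,7S)-7-methoxydodec-4-enoate
Product: 19 (4E,7S)-7-methoxydodec-4-enoic acid
Conditions: LiOH·H2O, THF/MeOH/H2O, rt; then 1 M HCl to pH 3
Reagents that add atoms: lithium hydroxide, [Li+].[OH-]
Why: Saponification of an unhindered ethyl ester; the γ,δ-alkene cannot move into conjugation under these mild conditions.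

Step 11
Reactants: 20 2-(prop-2-yn-1-yl)isoindoline-1,3-dione (N-propargylphthalimide)
Product: 21 2-[(2Z)-3-(4,4,5,5-tetramethyl-1,3,2-dioxaborolan-2-yl)-2-(tributylstannyl)prop-2-en-1-yl]isoindoline-1,3-dione
Conditions: B2pin2 (1.3 equiv), Bu3SnOMe (1.2 equiv), Cu(OAc)2 (2 mol%), PCy3 (7 mol%), MeCN, rt
Reagents that add atoms: bis(pinacolato)diboron, B1(OC(C)(C)C(C)(C)O1)B1OC(C)(C)C(C)(C)O1; tributyltin methoxide, CCCC[Sn](CCCC)(CCCC)OC
Why: Copper-catalysed three-component borylstannylation of a terminal alkyne: Cu–Bpin adds syn with boron at the terminal carbon and copper at the internal carbon, and Bu3SnOMe traps the alkenylcopper with retention, so that tin and boron are cis; the phthalimide carries no N–H that could protonate the alkenylcopper.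

Step 12
Reactants: 21 phthalimide-protected borylstannane
Product: 22 (2Z)-3-(4,4,5,5-tetramethyl-1,3,2-dioxaborolan-2-yl)-2-(tributylstannyl)prop-2-en-1-amine
Conditions: MeNH2 (33% in EtOH), rt; evaporate, use crude
Reagents that add atoms: none
Why: Aminolysis of the phthalimide (Gabriel-type deprotection) with methylamine at room temperature, conditions under which the alkenyl–tin and alkenyl–boron bonds are stable.

Step 13
Reactants: 19 (4E,7S)-7-methoxydodec-4-enoic acid; 22 amino borylstannane
Product: 24 (4E,7S)-7-methoxy-N-[(2Z)-3-(4,4,5,5-tetramethyl-1,3,2-dioxaborolan-2-yl)-2-(tributylstannyl)prop-2-en-1-yl]dodec-4-enamide, via benzotriazolyl ester 23 (not isolated)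
Conditions: 19, EDC·HCl, HOBt, CH2Cl2, 0 °C; then 22, i-Pr2NEt, rt
Reagents that add atoms: none
Why: Carbodiimide amide coupling through the HOBt active ester, which is preformed so that the acid-sensitive alkenylstannane meets only a buffered medium.

Step 14
Reactants: 9 (S)-2-bromo-3,6-dimethylcyclohex-2-en-1-one; 24 amide borylstannane
Product: 25 (4E,7S)-N-[(2E)-2-[(5S)-2,5-dimethyl-6-oxocyclohex-1-en-1-yl]-3-(4,4,5,5-tetramethyl-1,3,2-dioxaborolan-2-yl)prop-2-en-1-yl]-7-methoxydodec-4-enamide
Conditions: Pd(PPh3)4 (10 mol%), CuCl (5 equiv), LiCl (6 equiv), DMSO, rt to 50 °C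
Reagents that add atoms: none
Why: Stille coupling in its copper chloride-accelerated form for congested 1-substituted alkenylstannanes: the 2-bromoenone adds readily to zerovalent palladium, the C–Sn bond reacts while the pinacolboronate stays inert without base, alkene geometry is retained, and the neutral medium leaves the enolisable ring C6 centre untouched.

Step 15
Reactants: 25 boryl dienone
Product: 26 (4E,7S)-N-[(2E)-3-chloro-2-[(5S)-2,5-dimethyl-6-oxocyclohex-1-en-1-yl]prop-2-en-1-yl]-7-methoxydodec-4-enamide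
Conditions: CuCl2 (3 equiv), THF/MeOH/H2O, 40–50 °C
Reagents that add atoms: copper dichloride, [Cu+2].[Cl-].[Cl-]
Why: Copper-mediated chlorodeboronation of an alkenyl pinacolboronate (boron-to-copper transfer, then C–Cl reductive elimination from trivalent copper) with retention of geometry, which should give the (E) chloroalkene with chlorine cis to the ring; the temperature is kept low to protect the ring methyl centre from acid-promoted enolisation.

**Compound list**

1 | propanal | CCC=O | starting material
2 | but-3-en-2-one (methyl vinyl ketone) | CC(=O)C=C | starting material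
3 | (S)-2-methyl-5-oxohexanal | CC(=O)CC[C@H](C)C=O | intermediate
4 | carbon tetrabromide | BrC(Br)(Br)Br | starting material
5 | (S)-7,7-dibromo-5-methylhept-6-en-2-one | CC(=O)CC[C@H](C)C=C(Br)Br | intermediate
6 | (S)-7-bromo-5-methylhept-6-yn-2-one | CC(=O)CC[C@H](C)C#CBr | intermediate
7 | (5S,Z)-6-(bromomethylidene)-2-methoxy-2,5-dimethyloxane (both C2 epimers) | COC1(C)CC[C@H](C)/C(=C/Br)O1 | intermediate
8 | (6S)-2-bromo-3-methoxy-3,6-dimethylcyclohexan-1-one (C2/C3 isomers) | COC1(C)CC[C@H](C)C(=O)C1Br | intermediate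
9 | (S)-2-bromo-3,6-dimethylcyclohex-2-en-1-one | BrC1=C(C)CC[C@H](C)C1=O | intermediate
10 | methyl 3-oxooctanoate | CCCCCC(=O)CC(=O)OC | starting material
11 | methyl (S)-3-hydroxyoctanoate | CCCCC[C@@H](CC(=O)OC)O | intermediate
12 | methyl (S)-3-methoxyoctanoate | CCCCC[C@@H](CC(=O)OC)OC | intermediate
13 | (S)-3-methoxyoctanal | CCCCC[C@@H](CC=O)OC | intermediate
14 | vinylmagnesium bromide | C=C[Mg]Br | starting material
15 | (5S)-5-methoxydec-1-en-3-ol (both C3 epimers) | CCCCC[C@@H](CC(O)C=C)OC | intermediate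
16 | triethyl orthoacetate | CC(OCC)(OCC)OCC | starting material
17 | 1-ethoxy-1-{[(5S)-5-methoxydec-1-en-3-yl]oxy}ethene (ketene acetal) | CCCCC[C@@H](CC(OC(=C)OCC)C=C)OC | intermediate
18 | ethyl (4E,7S)-7-methoxydodec-4-enoate | CCCCC[C@@H](C/C=C/CCC(=O)OCC)OC | intermediate
19 | (4E,7S)-7-methoxydodec-4-enoic acid | CCCCC[C@@H](C/C=C/CCC(=O)O)OC | intermediate
20 | 2-(prop-2-yn-1-yl)isoindoline-1,3-dione | O=C1N(CC#C)C(=O)c2ccccc12 | starting material
21 | 2-[(2Z)-3-(4,4,5,5-tetramethyl-1,3,2-dioxaborolan-2-yl)-2-(tributylstannyl)prop-2-en-1-yl]isoindoline-1,3-dione | O=C1N(C/C(=C/B2OC(C)(C)C(C)(C)O2)[Sn](CCCC)(CCCC)CCCC)C(=O)c3ccccc13 | intermediate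
22 | (2Z)-3-(4,4,5,5-tetramethyl-1,3,2-dioxaborolan-2-yl)-2-(tributylstannyl)prop-2-en-1-amine | NC/C(=C/B1OC(C)(C)C(C)(C)O1)[Sn](CCCC)(CCCC)CCCC | intermediate
23 | 1H-benzotriazol-1-yl (4E,7S)-7-methoxydodec-4-enoate | CCCCC[C@@H](C/C=C/CCC(=O)On1nnc2ccccc12)OC | intermediate
24 | (4E,7S)-7-methoxy-N-[(2Z)-3-(4,4,5,5-tetramethyl-1,3,2-dioxaborolan-2-yl)-2-(tributylstannyl)prop-2-en-1-yl]dodec-4-enamide | CCCCC[C@@H](C/C=C/CCC(=O)NC/C(=C/B1OC(C)(C)C(C)(C)O1)[Sn](CCCC)(CCCC)CCCC)OC | intermediate
25 | (4E,7S)-N-[(2E)-2-[(5S)-2,5-dimethyl-6-oxocyclohex-1-en-1-yl]-3-(4,4,5,5-tetramethyl-1,3,2-dioxaborolan-2-yl)prop-2-en-1-yl]-7-methoxydodec-4-enamide | CCCCC[C@@H](C/C=C/CCC(=O)NC/C(=C/B1OC(C)(C)C(C)(C)O1)C1=C(C)CC[C@H](C)C1=O)OC | intermediate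
26 | (4E,7S)-N-[(2E)-3-chloro-2-[(5S)-2,5-dimethyl-6-oxocyclohex-1-en-1-yl]prop-2-en-1-yl]-7-methoxydodec-4-enamide | CCCCC[C@@H](C/C=C/CCC(=O)NC/C(=C/Cl)C1=C(C)CC[C@H](C)C1=O)OC | target

**Step count**

Total: 15 steps. Longest linear sequence: 9 steps (steps 5–10, 13, 14, 15).

**Steps most likely to fail**

1. Step 4 (proposed new method). The relay may stop at ketal 7 or at a simple methanol adduct of the alkyne without C–C bond formation. Acid-induced migration of the exocyclic enol ether of 7 into the ring would erase the methyl centre. Oxygen may also be delivered to C7. The fallback uses known reactions only, sets out from 6 and comes back at 9. Gold-catalysed hydration of the bromoalkyne [(Ph3P)AuNTf2, H2O, ClCH2CH2Cl, rt] should give (S)-1-bromo-3-methylheptane-2,6-dione F1. PPh3 in toluene converts it into [(S)-3-methyl-2,6-dioxoheptyl]triphenylphosphonium bromide F2. Aqueous Na2CO3 gives the keto ylide (S)-3-methyl-1-(triphenylphosphoranylidene)heptane-2,6-dione F3, in which phosphorus fixes C7 as the nucleophile. Heating F3 in toluene closes the ring by intramolecular Wittig reaction onto the methyl ketone to (S)-3,6-dimethylcyclohex-2-en-1-one F4. Br2 in CH2Cl2 at −20 °C adds to give (6S)-2,3-dibromo-3,6-dimethylcyclohexan-1-one F5, and Et3N eliminates HBr to return 9.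

2. Step 14. Transfer of the congested internal alkenyl group from tin to copper and palladium may be slow, so that protodestannylation by the amide N–H, homocoupling or reduction of 9 outrun the coupling. The fallback sets out from 9 (with 20 and 19) and comes back at 26; it masks the ketone and builds the diene by a three-component coupling. Luche reduction (NaBH4, CeCl3·7H2O, MeOH, −78 to 0 °C) gives (6S)-2-bromo-3,6-dimethylcyclohex-2-en-1-ol F6 as both C1 epimers. TBSOTf/2,6-lutidine gives tert-butyl{[(6S)-2-bromo-3,6-dimethylcyclohex-2-en-1-yl]oxy}dimethylsilane F7. Copper/palladium-catalysed alkenylboration of alkyne 20 with F7 and B2pin2 (CuCl/PCy3, Pd(OAc)2/XPhos, LiOt-Bu, toluene, 50 °C; syn addition) gives 2-[(2E)-2-[(5S)-6-(tert-butyldimethylsilyloxy)-2,5-dimethylcyclohex-1-en-1-yl]-3-(4,4,5,5-tetramethyl-1,3,2-dioxaborolan-2-yl)prop-2-en-1-yl]isoindoline-1,3-dione F8. CuCl2 in THF/MeOH/H2O gives 2-[(2E)-3-chloro-2-[(5S)-6-(tert-butyldimethylsilyloxy)-2,5-dimethylcyclohex-1-en-1-yl]prop-2-en-1-yl]isoindoline-1,3-dione F9. MeNH2 in EtOH frees (2E)-3-chloro-2-[(5S)-6-(tert-butyldimethylsilyloxy)-2,5-dimethylcyclohex-1-en-1-yl]prop-2-en-1-amine F10. EDC·HCl/HOBt coupling with 19 gives (4E,7S)-N-[(2E)-3-chloro-2-[(5S)-6-(tert-butyldimethylsilyloxy)-2,5-dimethylcyclohex-1-en-1-yl]prop-2-en-1-yl]-7-methoxydodec-4-enamide F11. Bu4NF in THF gives (4E,7S)-N-[(2E)-3-chloro-2-[(5S)-6-hydroxy-2,5-dimethylcyclohex-1-en-1-yl]prop-2-en-1-yl]-7-methoxydodec-4-enamide F12, and Dess–Martin periodinane (NaHCO3, CH2Cl2) oxidises it to 26.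

3. Step 15. The acid released during chlorodeboronation may promote enolisation at ring C6 and erode its configuration, or protodeboronation may compete with C–Cl bond formation. The fallback sets out from 25 and comes back at 26. NaIO4/NH4OAc in acetone/H2O cleaves the pinacol ester to [(1E)-2-[(5S)-2,5-dimethyl-6-oxocyclohex-1-en-1-yl]-3-{[(4E,7S)-7-methoxydodec-4-enoyl]amino}prop-1-en-1-yl]boronic acid F13. Ipso-chlorination of F13 with N-chlorosuccinimide and Et3N in MeCN at rt, a copper-free and nearly neutral halodeboronation that proceeds with retention, gives 26.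

**Further compounds**

F1 | step 4 | (S)-1-bromo-3-methylheptane-2,6-dione | CC(=O)CC[C@H](C)C(=O)CBr
F2 | step 4 | [(S)-3-methyl-2,6-dioxoheptyl]triphenylphosphonium bromide | CC(=O)CC[C@H](C)C(=O)C[P+](c1ccccc1)(c1ccccc1)c1ccccc1.[Br-]
F3 | step 4 | (S)-3-methyl-1-(triphenylphosphoranylidene)heptane-2,6-dione | CC(=O)CC[C@H](C)C(=O)C=P(c1ccccc1)(c1ccccc1)c1ccccc1
F4 | step 4 | (S)-3,6-dimethylcyclohex-2-en-1-one | CC1=CC(=O)[C@@H](C)CC1
F5 | step 4 | (6S)-2,3-dibromo-3,6-dimethylcyclohexan-1-one | CC1(Br)CC[C@H](C)C(=O)C1Br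
F6 | step 14 | (6S)-2-bromo-3,6-dimethylcyclohex-2-en-1-ol (both C1 epimers) | BrC1=C(C)CC[C@H](C)C1O
F7 | step 14 | tert-butyl{[(6S)-2-bromo-3,6-dimethylcyclohex-2-en-1-yl]oxy}dimethylsilane | BrC1=C(C)CC[C@H](C)C1O[Si](C)(C)C(C)(C)C
F8 | step 14 | 2-[(2E)-2-[(5S)-6-(tert-butyldimethylsilyloxy)-2,5-dimethylcyclohex-1-en-1-yl]-3-(4,4,5,5-tetramethyl-1,3,2-dioxaborolan-2-yl)prop-2-en-1-yl]isoindoline-1,3-dione | O=C1N(C/C(=C/B2OC(C)(C)C(C)(C)O2)C2=C(C)CC[C@H](C)C2O[Si](C)(C)C(C)(C)C)C(=O)c3ccccc13
F9 | step 14 | 2-[(2E)-3-chloro-2-[(5S)-6-(tert-butyldimethylsilyloxy)-2,5-dimethylcyclohex-1-en-1-yl]prop-2-en-1-yl]isoindoline-1,3-dione | O=C1N(C/C(=C/Cl)C2=C(C)CC[C@H](C)C2O[Si](C)(C)C(C)(C)C)C(=O)c3ccccc13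
F10 | step 14 | (2E)-3-chloro-2-[(5S)-6-(tert-butyldimethylsilyloxy)-2,5-dimethylcyclohex-1-en-1-yl]prop-2-en-1-amine | NC/C(=C/Cl)C1=C(C)CC[C@H](C)C1O[Si](C)(C)C(C)(C)C
F11 | step 14 | (4E,7S)-N-[(2E)-3-chloro-2-[(5S)-6-(tert-butyldimethylsilyloxy)-2,5-dimethylcyclohex-1-en-1-yl]prop-2-en-1-yl]-7-methoxydodec-4-enamide | CCCCC[C@@H](C/C=C/CCC(=O)NC/C(=C/Cl)C1=C(C)CC[C@H](C)C1O[Si](C)(C)C(C)(C)C)OC
F12 | step 14 | (4E,7S)-N-[(2E)-3-chloro-2-[(5S)-6-hydroxy-2,5-dimethylcyclohex-1-en-1-yl]prop-2-en-1-yl]-7-methoxydodec-4-enamide | CCCCC[C@@H](C/C=C/CCC(=O)NC/C(=C/Cl)C1=C(C)CC[C@H](C)C1O)OC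
F13 | step 15 | [(1E)-2-[(5S)-2,5-dimethyl-6-oxocyclohex-1-en-1-yl]-3-{[(4E,7S)-7-methoxydodec-4-enoyl]amino}prop-1-en-1-yl]boronic acid | CCCCC[C@@H](C/C=C/CCC(=O)NC/C(=C/B(O)O)C1=C(C)CC[C@H](C)C1=O)OC
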